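## The problem

Target 17 is a (2S)-flavanone. Ring A is fused to the pyranone ring C, the 3,4-dihydroxyphenyl ring B sits on C2, C7 carries a methoxy group, and C8 carries an (E)-4-hydroxy-3-methylbut-2-enyl chain (C1''–C4'').

- **Stereocentre.** C2 is the only stereocentre, so nothing in the molecule can relay chirality to it. It has to come from a catalyst- or reagent-controlled step and then survive to the end.
- **Fragility of C2.** Base opens ring C by a retro-oxa-Michael reaction to the achiral 2'-hydroxychalcone. Acid can ionise the benzylic C2–O1 bond, and does so more easily the more electron-rich ring B is.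
- **Catechol.** It must be masked by groups that come off without base and without touching the C7 methyl ether, which excludes methyl ethers on ring B.
- **Side chain.** It sits between O1 and the C7 methoxy group, its trisubstituted alkene must be E, and its allylic alcohol and the C4 ketone restrict the late-stage oxidants, hydrides and acids.
- **Enabling feature.** C8a bears O1. Of its two ortho carbons, C8 is substituted, while C4a is free and para to the C7 methoxy group. An acyl cation tethered to O1 through C2 and C3 can therefore reach only C4a and is electronically directed to it, so forming the C4–C4a bond by intramolecular acylation closes ring C.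

## Retrosynthesis

**17 ⇒ 16 ⇒ 15 (no skeletal bond cut).** The two phenolic O–acetyl bonds are removed last, and the C4'' alcohol is traced back to the aldehyde of enal 15. Acetates keep ring B electron-poor through every acidic step and can be removed by acid-catalysed methanolysis, so no base meets the flavanone. The alcohol is taken back to 15 because an (E)-2-methyl enal is what olefin metathesis delivers with dependable geometry. The forward reduction must distinguish the aldehyde from the C4 aryl ketone.

**15 ⇒ 13 + 14 (C2''=C3'').** The alkene of the chain is cut by cross-metathesis between allylarene 13 and methacrolein 14. The neighbouring option is to attach the complete chain at C8 as an allyl-metal reagent. That would pass through a 1,1-disubstituted η3-allyl palladium species whose syn/anti exchange can scramble the alkene geometry and the point of attachment. Oxidising a prenyl group is shorter but gives alcohol/aldehyde mixtures. Metathesis with an enal is under thermodynamic control and gives the E isomer. Compound 13 is simpler by a C2 unit and has no alkene geometry.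

**13 ⇒ 11 + 12 (C8–C1'').** The allyl group is joined to C8 by Stille coupling of bromide 11 with allyltributylstannane 12. The coupling runs without base or fluoride, which suits the base-labile C2 and the aryl acetates. The bromine has already done a first duty in 11 as the blocking group at C8. The forward step needs oxidative addition into a bromide flanked by two oxygen substituents, hence a bulky, electron-rich phosphine.

**11 ⇒ 9, via 10 (C4–C4a; key disconnection).** Ring C is opened at the aryl ketone bond, giving acid 9, an open-chain compound with one stereocentre. Cutting O1–C2 instead would lead to a chalcone whose ring closure is reversible and not stereocontrolled. Cutting C4–C4a brings C4 in at the ketone oxidation level, uses the ortho/para pattern of ring A, and makes or breaks no bond at C2. The forward reaction must activate the acid without eliminating the aryloxide and without ionising C2–O1. The plan for this is an acid chloride 10, a moderate Lewis acid at low temperature, and the electron-poor diacetate ring B.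

**9 ⇒ 7, via 8 (carboxyl from vinyl).** The carboxyl carbon is traced back to the internal carbon of a terminal alkene. An ester already in place during ether formation would acidify the C3 hydrogens and divert the substitution into dehydration to a cinnamate. A vinyl group is inert there and becomes the acid in one operation afterwards. The forward step needs ozone to take the alkene and not the arenes, and the β-aryloxy aldehyde 8 must be oxidised without being stored.

**7 ⇒ 5 + 6 (C2–O1).** The aryl ether bond is cut to carbinol 5 and 2-bromo-3-methoxyphenol 6, to be joined by Mitsunobu reaction with inversion, (R)-5 to (S)-7. Phenol addition to a cinnamate offers no stereocontrol, and arylation of an alkoxide needs strong base that the acetates do not survive. Phenol 6 is purchased with bromine and methoxy group in place, so ring A needs no substitution chemistry. The forward step needs clean SN2 at a benzylic carbinol, which the electron-poor aryl group favours.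

**5 ⇒ 2 + 3, via 4 (C2–C3).** The carbinol C–C bond is cut to aldehyde 2 and allylboronate 3, joined by a chiral phosphoric acid-catalysed allylboration. This creates the stereocentre and the three-carbon handle in one step under neutral conditions. Asymmetric reduction of a ketone would first require that ketone to be made. The forward step needs Re-face selectivity.

**2 ⇒ 1 (O–acetyl).** Aldehyde 2 is the diacetate of purchased 3,4-dihydroxybenzaldehyde 1.

## Roads not taken

**Alternative 1: ring A built by cycloaddition.**
- *Cut:* C4a–C8a and C5–C6 of ring A.
- *Forward key step:* a 1,3-dioxygenated silyl ketene acetal diene that already carries the C8 chain adds to an alkynyl methyl ketone in a Diels–Alder reaction. The adduct loses methanol and aromatises to acetophenone A1.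
- *Merits:* the cycloaddition fixes the positions of all four ring A substituents. The chain arrives intact with its E alkene, so no coupling is needed at crowded C8 and no late adjustment of the chain. In this respect the road is better than the chosen plan, which spends steps 6 to 8 on the chain.
- *Weak points:* a benzene ring is constructed that can be bought as 6. The diene needs several steps and is hydrolytically labile. C2 is not addressed at all: after A1 the B ring must be condensed on under base, and the 2'-hydroxychalcone must be closed enantioselectively, a reversible reaction for which catalysts give high selectivity mainly on specially activated chalcones.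
- *Comparison:* the chosen plan sets against the easier chain a purchased ring A and a stereocentre fixed by two reliable operations (steps 2 and 3) before the ring exists.

**Alternative 2: polyketide-style folding of ring A.**
- *Cut:* C4a–C5, with ring A unravelled into a chain on a preformed (2S)-2-aryl-dihydropyranone.
- *Forward key step:* mild acid frees a chain aldehyde, C4a adds to it, and dehydration and enolisation aromatise the ring to the C7 phenol A2.
- *Merits:* C2 is set early by asymmetric formation of the dihydropyranone, a reaction class as dependable as the allylboration used here. Ring A is formed regiospecifically and no cross-coupling is needed.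
- *Weak points:* the chain bearing the side chain must be assembled and attached in a long linear sequence. The acid that drives the aldol and aromatisation acts on a dihydropyranone whose C2–O1 bond can open. A2 still needs O-methylation at C7, which requires base in the presence of the flavanone, and removal of three silyl groups.
- *Comparison:* the chosen plan buys the methyl ether with 6 and carries only acid-removable acetates. In return it accepts a late palladium coupling that this road avoids.

**Alternative 3: asymmetric ortho-quinone methide cycloaddition.**
- *Cut:* C3–C4 and O1–C2 together.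
- *Forward key step:* a chiral BINOL-derived phosphoric acid ionises an acetal on the ring A fragment to a 4-methoxy ortho-quinone methide, which adds the ring B styrene in an oxa-[4+2] reaction to give the cis-4-methoxyflavan A3.
- *Merits:* this is the most convergent road. Both bonds of ring C and the stereocentre are formed in one catalytic step from two arenes, which the chosen plan cannot match in convergence.
- *Weak points:* the electron-poor oxa-diene needs an electron-rich styrene, but the acetylated catechol makes the styrene electron-poor; an unprotected or alkylated one would polymerise or resist clean deprotection. The trisubstituted alkene of the chain is a better 2π partner than the styrene and is acid-sensitive. C4 arrives as a methyl ether, so ether cleavage and benzylic oxidation must follow beside an allylic system.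
- *Comparison:* the chosen plan delivers C4 directly as the ketone and carries only a bromine through its key step. It pays for this with a longer linear sequence.

Key step: step 5

Assumption: (R)-TRIP is taken to direct allyl transfer to the Re face of aldehyde 2, as it does for aryl aldehydes in general, giving the (R)-carbinol; phenol 6 is used as purchased.

## Route

Step 1
Reactants: 1 3,4-dihydroxybenzaldehyde
Product: 2 3,4-diacetoxybenzaldehyde (4-formyl-1,2-phenylene diacetate)
Conditions: Ac2O, pyridine, DMAP (cat.), CH2Cl2, 0 °C to rt
Reagents that add atoms: acetic anhydride, CC(=O)OC(C)=O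
Why: Base-catalysed O-acylation of both phenols; the acetates mask the catechol and make ring B electron-poor for steps 3 and 5.

Step 2
Reactants: 2 3,4-diacetoxybenzaldehyde; 3 allylboronic acid pinacol ester (2-allyl-4,4,5,5-tetramethyl-1,3,2-dioxaborolane)
Product: 5 (R)-1-(3,4-diacetoxyphenyl)but-3-en-1-ol, via O-pinacolboryl ether 4 (not isolated)
Conditions: (R)-TRIP [(R)-3,3'-bis(2,4,6-triisopropylphenyl)-1,1'-binaphthyl-2,2'-diyl hydrogen phosphate] (5 mol %), toluene, −30 °C; aqueous work-up
Reagents that add atoms: none
Why: Chiral phosphoric acid-catalysed allylboration through a closed chair transition state in which the acid binds the boronate oxygen and the formyl hydrogen; the catalyst directs allyl to the Re face and so sets the (R)-carbinol, the neutral conditions leave the aryl acetates alone, and borate 4 is hydrolysed on work-up.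

Step 3
Reactants: 5 (R)-1-(3,4-diacetoxyphenyl)but-3-en-1-ol; 6 2-bromo-3-methoxyphenol
Product: 7 4-[(1S)-1-(2-bromo-3-methoxyphenoxy)but-3-en-1-yl]-1,2-phenylene diacetate
Conditions: PPh3, DIAD, toluene, 0 °C to rt (DIAD added slowly)
Reagents that add atoms: none
Why: Mitsunobu etherification; the phenoxide of the acidic ortho-bromophenol displaces the alkoxyphosphonium group by SN2 with inversion, turning (R)-5 into (S)-7. The electron-poor aryl group disfavours ionisation, and the homoallylic carbinol has no carbonyl-acidified hydrogens to drive dehydration.

Step 4
Reactants: 7 4-[(1S)-1-(2-bromo-3-methoxyphenoxy)but-3-en-1-yl]-1,2-phenylene diacetate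
Product: 9 (3S)-3-(2-bromo-3-methoxyphenoxy)-3-(3,4-diacetoxyphenyl)propanoic acid, via β-aryloxy aldehyde 8 (not isolated)
Conditions: O3, CH2Cl2, −78 °C (Sudan Red 7B end point), then PPh3, −78 °C to rt; crude 8, NaClO2, NaH2PO4, 2-methylbut-2-ene, t-BuOH/H2O, 0 °C to rt
Reagents that add atoms: ozone, O=[O+][O-]; sodium chlorite, [Na+].[O-]Cl=O
Why: Ozonolysis of the terminal alkene with reductive work-up followed by Pinnick oxidation; the alkene reacts with ozone much faster than either arene, the aldehyde is oxidised at once under weakly acidic buffer so the aryloxide is not eliminated, and C2 is not involved.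

Step 5
Reactants: 9 (3S)-3-(2-bromo-3-methoxyphenoxy)-3-(3,4-diacetoxyphenyl)propanoic acid
Product: 11 (2S)-8-bromo-7-methoxy-3',4'-diacetoxyflavanone (4-[(2S)-8-bromo-7-methoxy-4-oxochroman-2-yl]-1,2-phenylene diacetate), via acid chloride 10 (not isolated)
Conditions: (COCl)2, DMF (cat.), CH2Cl2, 0 °C to rt; concentrate; SnCl4 (excess), CH2Cl2, −20 to 0 °C
Reagents that add atoms: oxalyl chloride, O=C(Cl)C(=O)Cl (supplies the chlorine of 10; no reagent atom remains in 11)
Why: The acid is converted to chloride 10, SnCl4 polarises it to an acylium-type electrophile, C4a attacks to give a Wheland intermediate, and loss of a proton forms the C4–C4a bond. The closest known reaction type is the intramolecular Friedel–Crafts acylation of 3-aryloxypropanoic and 3-aryl-3-aryloxypropanoic acids to chroman-4-ones and flavanones. Ring C closes as a six-membered ring by 6-exo attack of the arene carbon on the acyl carbon, with the C=O bond left outside the ring. No stereocentre is formed and no bond at C2 is made or broken, so the (S) configuration from step 3 is carried through. The step needs regioselectivity for C4a, which is secured because the three-atom tether reaches only the two carbons ortho to O1, C8 is blocked by bromine, and C4a is activated by the para methoxy group and by O1. It also needs the benzylic C2–O1 bond to stay intact, which the two acetates secure by making ring B too electron-poor to support a C2 cation. The absence of base and the low temperature hold back loss of the aryloxide by elimination, and aryl acetates tolerate SnCl4 at or below 0 °C.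

Step 6
Reactants: 11 (2S)-8-bromo-7-methoxy-3',4'-diacetoxyflavanone; 12 allyltributylstannane
Product: 13 (2S)-8-allyl-7-methoxy-3',4'-diacetoxyflavanone
Conditions: Pd(P(t-Bu)3)2 (5 mol %), toluene, 80 °C
Reagents that add atoms: none
Why: Stille coupling; zerovalent palladium with a bulky electron-rich phosphine inserts into the hindered C8–Br bond, the allyl group is transferred from tin, and reductive elimination forms C8–C1''. No base or fluoride is present, so C2 and the acetates are safe, and an unsubstituted allyl group raises no regiochemical or geometric question.

Step 7
Reactants: 13 (2S)-8-allyl-7-methoxy-3',4'-diacetoxyflavanone; 14 methacrolein (2-methylprop-2-enal, excess)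
Product: 15 (2S)-7-methoxy-8-[(2E)-3-methyl-4-oxobut-2-en-1-yl]-3',4'-diacetoxyflavanone
Conditions: second-generation Grubbs catalyst (H2IMes)(PCy3)Cl2Ru=CHPh (5 mol %), CH2Cl2, 40 °C
Reagents that add atoms: none
Why: Olefin cross-metathesis of a terminal allylarene with a 1,1-disubstituted enal; the conjugated trisubstituted product does not re-enter metathesis and forms under thermodynamic control as the E isomer (aldehyde trans to the C1'' methylene), which sets the alkene geometry.

Step 8
Reactants: 15 (2S)-7-methoxy-8-[(2E)-3-methyl-4-oxobut-2-en-1-yl]-3',4'-diacetoxyflavanone
Product: 16 (2S)-8-[(2E)-4-hydroxy-3-methylbut-2-en-1-yl]-7-methoxy-3',4'-diacetoxyflavanone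
Conditions: NaBH4, EtOH/CH2Cl2 (3:7), −78 °C
Reagents that add atoms: none
Why: Chemoselective 1,2-reduction of an aldehyde beside a ketone at low temperature; the C4 carbonyl is a deactivated aryl ketone with ortho and para oxygen donors, and the short exposure at −78 °C does not open ring C or cleave the acetates.

Step 9
Reactants: 16 (2S)-8-[(2E)-4-hydroxy-3-methylbut-2-en-1-yl]-7-methoxy-3',4'-diacetoxyflavanone
Product: 17 (2S)-3',4'-dihydroxy-8-[(2E)-4-hydroxy-3-methylbut-2-en-1-yl]-7-methoxyflavanone (CNP0503781.1)
Conditions: HCl (1.25 M in MeOH), 0 °C to rt
Reagents that add atoms: none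
Why: Acid-catalysed transesterification of the two aryl acetates to methanol; acid is used because base would open ring C to the chalcone and racemise C2, and the primary allylic alcohol, which lacks a cation-stabilising substituent, and the methyl ether should tolerate dilute acid.

## Compound list

1 | 3,4-dihydroxybenzaldehyde | O=Cc1ccc(O)c(O)c1 | starting material
2 | 3,4-diacetoxybenzaldehyde | CC(=O)Oc1ccc(C=O)cc1OC(C)=O | intermediate
3 | allylboronic acid pinacol ester | C=CCB1OC(C)(C)C(C)(C)O1 | starting material
4 | 4-[(1R)-1-[(4,4,5,5-tetramethyl-1,3,2-dioxaborolan-2-yl)oxy]but-3-en-1-yl]-1,2-phenylene diacetate | C=CC[C@@H](OB1OC(C)(C)C(C)(C)O1)c1ccc(OC(C)=O)c(OC(C)=O)c1 | intermediate (not isolated)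
5 | (R)-1-(3,4-diacetoxyphenyl)but-3-en-1-ol | C=CC[C@@H](O)c1ccc(OC(C)=O)c(OC(C)=O)c1 | intermediate
6 | 2-bromo-3-methoxyphenol | COc1cccc(O)c1Br | starting material
7 | 4-[(1S)-1-(2-bromo-3-methoxyphenoxy)but-3-en-1-yl]-1,2-phenylene diacetate | C=CC[C@H](Oc1cccc(OC)c1Br)c1ccc(OC(C)=O)c(OC(C)=O)c1 | intermediate
8 | (3S)-3-(2-bromo-3-methoxyphenoxy)-3-(3,4-diacetoxyphenyl)propanal | O=CC[C@H](Oc1cccc(OC)c1Br)c1ccc(OC(C)=O)c(OC(C)=O)c1 | intermediate (not isolated)
9 | (3S)-3-(2-bromo-3-methoxyphenoxy)-3-(3,4-diacetoxyphenyl)propanoic acid | O=C(O)C[C@H](Oc1cccc(OC)c1Br)c1ccc(OC(C)=O)c(OC(C)=O)c1 | intermediate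
10 | (3S)-3-(2-bromo-3-methoxyphenoxy)-3-(3,4-diacetoxyphenyl)propanoyl chloride | O=C(Cl)C[C@H](Oc1cccc(OC)c1Br)c1ccc(OC(C)=O)c(OC(C)=O)c1 | intermediate (not isolated)
11 | (2S)-8-bromo-7-methoxy-3',4'-diacetoxyflavanone | COc1ccc2c(c1Br)O[C@H](c1ccc(OC(C)=O)c(OC(C)=O)c1)CC2=O | intermediate
12 | allyltributylstannane | C=CC[Sn](CCCC)(CCCC)CCCC | starting material
13 | (2S)-8-allyl-7-methoxy-3',4'-diacetoxyflavanone | COc1ccc2c(c1CC=C)O[C@H](c1ccc(OC(C)=O)c(OC(C)=O)c1)CC2=O | intermediate
14 | methacrolein | C=C(C)C=O | starting material
15 | (2S)-7-methoxy-8-[(2E)-3-methyl-4-oxobut-2-en-1-yl]-3',4'-diacetoxyflavanone | COc1ccc2c(c1C/C=C(\C)C=O)O[C@H](c1ccc(OC(C)=O)c(OC(C)=O)c1)CC2=O | intermediate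
16 | (2S)-8-[(2E)-4-hydroxy-3-methylbut-2-en-1-yl]-7-methoxy-3',4'-diacetoxyflavanone | COc1ccc2c(c1C/C=C(\C)CO)O[C@H](c1ccc(OC(C)=O)c(OC(C)=O)c1)CC2=O | intermediate
17 | (2S)-3',4'-dihydroxy-8-[(2E)-4-hydroxy-3-methylbut-2-en-1-yl]-7-methoxyflavanone | COc1ccc2c(c1C/C=C(\C)CO)O[C@H](c1ccc(O)c(O)c1)CC2=O | target

## Step count and least certain steps

Total step count: 9. Longest linear sequence: 9 steps (1 to 17); 3, 6, 12 and 14 are purchased and enter at steps 2, 3, 6 and 7.

**Step 5 (key step).** The most likely failure is erosion of the C2 configuration. Bromine at C8 and tin bound to the two acetates slow the closure, and during a slow closure SnCl4 or the HCl formed can promote reversible heterolysis of C2–O1 in 10, or reversible ring–chain opening of 11 to the chalcone. The fallback keeps the closure and corrects the configuration afterwards by kinetic resolution. It sets out from 11 of reduced enantiomeric purity and comes back to 11. Asymmetric transfer hydrogenation is used with RuCl(p-cymene)[(R,R)-TsDPEN] or its enantiomer, whichever reduces the (2R) ketone faster, in HCO2H/Et3N and EtOAc at rt. It should convert the minor enantiomer into (2R,4R)-8-bromo-7-methoxy-3',4'-diacetoxyflavan-4-ol F1, from which unreacted (2S)-11 is separated by chromatography.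

**Step 3.** The most likely failure is E2 elimination of the activated carbinol to the conjugated 1-aryl-1,3-butadiene, competing with substitution by a phenoxide hindered by its ortho bromine. Transfer of an acetyl group from 5 to that phenoxide is a second drain. The fallback gives up substitution at C2 and sets the stereocentre after the ring is closed. It sets out from 6 and comes back at 11, and would replace step 5 as well should the closure itself fail.
- Phenol 6 is O-alkylated with 3-bromopropanoic acid (aqueous NaOH) to 3-(2-bromo-3-methoxyphenoxy)propanoic acid F2.
- P2O5 in MeSO3H closes F2 to 8-bromo-7-methoxychroman-4-one F3. This is the same C4–C4a acylation, on a substrate with no stereocentre and no benzylic ether.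
- 2-Iodoxybenzoic acid in DMSO dehydrogenates F3 to 8-bromo-7-methoxychromone F4.
- The ring B donor is made from catechol diacetate by C–H borylation with B2pin2 ([Ir(OMe)(cod)]2, 4,4'-di-tert-butyl-2,2'-bipyridine) to 4-(4,4,5,5-tetramethyl-1,3,2-dioxaborolan-2-yl)-1,2-phenylene diacetate F5, followed by NaIO4/aqueous HCl cleavage to (3,4-diacetoxyphenyl)boronic acid F6.
- Pd(OCOCF3)2, with the enantiomer of 4-tert-butyl-2-(pyridin-2-yl)-4,5-dihydrooxazole that leads to the (2S) product, adds F6 to F4 (NH4PF6, H2O, 1,2-dichloroethane, 60 °C) and gives 11. The catalyst stays divalent palladium throughout, so the C8 bromide is not touched.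

**Step 4.** The most likely failure is over-oxidation: near the end point ozone begins to attack the electron-rich bromodialkoxybenzene ring of 7, since its selectivity for the alkene is finite. The fallback replaces ozone by a two-stage cleavage. It sets out from 7 and comes back at 8. Dihydroxylation with OsO4 (cat.) and N-methylmorpholine N-oxide in acetone/H2O gives 4-[(1S)-1-(2-bromo-3-methoxyphenoxy)-3,4-dihydroxybutyl]-1,2-phenylene diacetate F7 (both epimers at the new carbinol carbon). NaIO4 on silica in CH2Cl2 cleaves F7 to 8, which goes straight into the chlorite oxidation of step 4.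

**Step 8.** The most likely failure is competing hydride addition to the C4 ketone, or conjugate reduction of the enal, if the rate difference at −78 °C proves too small. The fallback avoids the aldehyde oxidation level. It sets out from 13 and comes back at 16. Cross-metathesis of 13 with 2-methylbut-2-ene (second-generation Grubbs catalyst, CH2Cl2, 40 °C) gives (2S)-7-methoxy-8-(3-methylbut-2-en-1-yl)-3',4'-diacetoxyflavanone F8. Allylic hydroxylation with SeO2 (cat.) and t-BuOOH in CH2Cl2 at rt, which is selective for the (E)-methyl group of a trisubstituted alkene, then gives 16.

## Further compounds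

F1 | step 5 | (2R,4R)-8-bromo-7-methoxy-3',4'-diacetoxyflavan-4-ol | COc1ccc2c(c1Br)O[C@@H](c1ccc(OC(C)=O)c(OC(C)=O)c1)C[C@H]2O
F2 | step 3 | 3-(2-bromo-3-methoxyphenoxy)propanoic acid | COc1cccc(OCCC(=O)O)c1Br
F3 | step 3 | 8-bromo-7-methoxychroman-4-one | COc1ccc2c(c1Br)OCCC2=O
F4 | step 3 | 8-bromo-7-methoxy-4H-chromen-4-one | COc1ccc2c(c1Br)occc2=O
F5 | step 3 | 4-(4,4,5,5-tetramethyl-1,3,2-dioxaborolan-2-yl)-1,2-phenylene diacetate | CC(=O)Oc1ccc(B2OC(C)(C)C(C)(C)O2)cc1OC(C)=O
F6 | step 3 | (3,4-diacetoxyphenyl)boronic acid | CC(=O)Oc1ccc(B(O)O)cc1OC(C)=O
F7 | step 4 | 4-[(1S)-1-(2-bromo-3-methoxyphenoxy)-3,4-dihydroxybutyl]-1,2-phenylene diacetate | OCC(O)C[C@H](Oc1cccc(OC)c1Br)c1ccc(OC(C)=O)c(OC(C)=O)c1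
F8 | step 8 | (2S)-7-methoxy-8-(3-methylbut-2-en-1-yl)-3',4'-diacetoxyflavanone | COc1ccc2c(c1CC=C(C)C)O[C@H](c1ccc(OC(C)=O)c(OC(C)=O)c1)CC2=O
A1 | alternative 1 | 2'-hydroxy-4'-methoxy-3'-[(E)-4-(tert-butyldimethylsilyloxy)-3-methylbut-2-enyl]acetophenone | COc1ccc(C(C)=O)c(O)c1C/C=C(\C)CO[Si](C)(C)C(C)(C)C
A2 | alternative 2 | (2S)-7-hydroxy-8-[(E)-4-(tert-butyldimethylsilyloxy)-3-methylbut-2-enyl]-3',4'-bis(tert-butyldimethylsilyloxy)flavanone | Oc1ccc2c(c1C/C=C(\C)CO[Si](C)(C)C(C)(C)C)O[C@H](c1ccc(O[Si](C)(C)C(C)(C)C)c(O[Si](C)(C)C(C)(C)C)c1)CC2=O
A3 | alternative 3 | (2S,4S)-cis-4,7-dimethoxy-8-[(E)-4-(tert-butyldimethylsilyloxy)-3-methylbut-2-enyl]-3',4'-diacetoxyflavan | COc1ccc2c(c1C/C=C(\C)CO[Si](C)(C)C(C)(C)C)O[C@H](c1ccc(OC(C)=O)c(OC(C)=O)c1)C[C@@H]2OC
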